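## Structural features

Lignan numbering is used: ring A carries the side chain C7–C8–C9 at C1, and primed locants belong to ring B. The target is an 8-O-4′ neolignan. A guaiacyl ring A (4-hydroxy-3-methoxyphenyl) is bonded to C7 of a glycerol-type chain, and the oxygen on C8 is the phenolic oxygen of a syringyl ring B, which has a methoxy group on each side of the ether and an (E)-3-hydroxyprop-1-enyl chain para to it. The two arenes are the only rings, so the two stereocentres, the benzylic carbinol C7 (R) and the aryloxy methine C8 (R), are neighbours in an open chain and form the threo pair, with the primary alcohol C9 on the far side of C8. Fragile elements are the free phenol para to a benzylic alcohol (quinone methide formation in base or on heating, benzylic ionisation in acid) and the electron-rich cinnamyl alcohol (acid, oxidants, hydrogenolysis). At the carbonyl oxidation level of C9 the beta-hydroxy alpha-aryloxy array is also fragile (retro-aldol cleavage, beta-elimination, epimerisation at C8). The real difficulty is absolute and relative control of two contiguous oxygenated stereocentres in a flexible chain, one of them bonded to a di-ortho-substituted, poorly nucleophilic phenol oxygen. The key step exploits the fact that C7–O is beta and C8–O alpha to C9: with C9 as an ester, C7=C8 of a (Z)-2-aryloxy-3-arylacrylate is a Michael acceptor whose beta carbon C7 can take up boron as a masked hydroxyl while C8 receives a proton.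

## Logic of the disconnections

**18 from 17.** Only the O–Si bond at the ring A phenol is cut. The phenol stays silylated to the end because the free para-hydroxybenzyl alcohol is the most sensitive element of the target. The forward step must cleave one aryl silyl ether beside three free alcohols and the cinnamyl alkene, which buffered fluoride should do.

**17 from 16.** No skeletal bond is cut; the C–H bonds at the two primary carbinol carbons C9 and C9′ are traced back to two ethyl esters. Carrying C9 as an ester this far lets one hydride reagent finish both chains at once. The demand is complete reduction of a hindered alpha-aryloxy ester and 1,2-reduction of a cinnamate without disturbing C8.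

**16 from 14 and 15.** The C7′=C8′ double bond is cut, which removes the whole ring B side chain and leaves an aryl aldehyde. The forward olefination must be (E)-selective and must not be basic, because 14 is a beta-hydroxy alpha-aryloxy ester; a stabilised ylide without added base meets this.

**14 from 13.** The aldehyde is traced back to its dioxolane (two acetal C–O bonds). The mask is needed because a free aldehyde would not survive the enolate, copper boryl and oxidation chemistry. The forward hydrolysis must use acid weak enough not to ionise C7–OH; the ester on C8 disfavours that ionisation, which is why the acetal is removed at this stage and not after ester reduction.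

**13 from 12.** The C7–O bond is traced back to a C7–B bond. Boron is the nucleophile-compatible surrogate of hydroxyl that a conjugate addition can deliver, and its oxidation is stereoretentive. The demand is an oxidation fast and mild enough to outrun elimination of boron and aryloxide and retro-aldol cleavage.

**12 from 10 and 11.** The C7–B and C8–H bonds are cut, which removes both stereocentres and leaves a planar trisubstituted acrylate plus the diboron reagent. This is the strategic simplification: all chirality comes from a catalyst. The forward step must differentiate the alkene faces at C7 and must protonate the enolate at C8 in the threo sense.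

**10 from 8 (through 9).** The C7=C8 pi bond is traced back to a beta-hydroxy ester by dehydration. This deliberately erases the uncontrolled stereocentres of 8. The demand is a single alkene geometry, since the catalyst reads the geometry.

**8 from 4 and 6 (through 7).** The C7–C8 sigma bond is cut in the aldol sense, separating the ring A aldehyde from the ring B aryloxyacetate. Both halves become simple one-ring compounds. The demand is clean enolate formation and addition at low temperature.

**6 from 5, and 4 from 3 from 1 and 2.** The aryl O–Si bond, the acetal C–O bonds and the O4′–C8 ether bond are cut. The ether is made first, by alkylation of the free phenol, and the acetal second, because a dioxolane para to a free phenol is too labile and the free para-hydroxy aldehyde acetalises poorly. A triisopropylsilyl group is chosen for the ring A phenol because a smaller silyl ether would be at risk under DBU, catalytic ethoxide and aqueous perborate.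

## Other disconnections considered

**Alternative 1:** The cut is the C8–O4′ aryl ether bond. In the forward direction the sodium salt of 4-bromo-2,6-dimethoxyphenol A2 would attack the allyliridium species formed from the linear carbonate methyl (2E,4S)-4-(tert-butyldimethylsilyloxy)-4-[3-methoxy-4-(triisopropylsilyloxy)phenyl]but-2-en-1-yl carbonate A1 with [Ir(cod)Cl]2 and a chiral phosphoramidite. Attack at the substituted terminus would give the branched ether A3, with a vinyl group as latent C9 and an aryl bromide as anchor for the ring B side chain.
- In its favour: the difficult aryl ether bond and the C8 configuration are made together under catalyst control, and A3 has two well-differentiated handles.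
- Against it here: the phenoxide is flanked by two methoxy groups and the allyl terminus it must reach is flanked by the silyloxy-bearing C7, which should slow the substitution and erode the branched preference. C7 in A1 needs its own asymmetric step and may be matched or mismatched with the ligand. After A3 the vinyl group must be cleaved oxidatively beside two electron-rich arenes, the bromide elaborated by palladium-catalysed coupling and reduction, and two different silyl ethers removed.
- Comparison: structurally both plans keep the two aryl units intact and differ in which bond to C8 is made last. Mechanistically alternative 1 is the better on C8, which it sets by the catalyst where the chosen plan relies on an enolate protonation; the chosen plan is the better on C7, which it sets in the same catalytic step. On step economy the chosen plan is shorter, since A1 and the elaboration of A3 each cost several steps.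

**Alternative 2:** The cut is the bond between ring A C1 and C7. In the forward direction the aryl Grignard reagent [4-(tert-butyldimethylsilyloxy)-3-methoxyphenyl]magnesium bromide A5 would add to the aldehyde (2R)-3-(tert-butyldimethylsilyloxy)-2-{4-[(E)-3-(tert-butyldimethylsilyloxy)prop-1-en-1-yl]-2,6-dimethoxyphenoxy}propanal A4 in the presence of MgBr2·OEt2. A magnesium chelate between the carbonyl oxygen and the C8 aryloxy oxygen would direct the aryl group to the face that gives the threo carbinol A6.
- In its favour: A6 already holds every carbon of the target, ring B side chain included, and one global desilylation would finish the synthesis. On step economy after the key step this alternative is the better.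
- Against it here: A4 has an acidic C8–H and a beta-silyloxy group, so racemisation and beta-elimination threaten under a basic Grignard reagent. Its preparation needs etherification of the hindered syringyl oxygen at a secondary carbon with clean inversion. The chelate must involve a weakly basic, shielded aryl ether oxygen, so the non-chelated polar pathway leading to the erythro epimer may compete.
- Comparison: structurally alternative 2 is the more convergent. Mechanistically the two plans are equal in leaving one centre to substrate control (C7 there, C8 in the chosen plan), but the chosen plan creates its absolute configuration catalytically from achiral materials, whereas A4 must carry C8 through a racemisation-prone stage. On total step count the two should be close, the gain after A6 being spent on making A4.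

**Alternative 3:** The cut is the C7–C8 bond. In the forward direction n-BuLi would deprotonate the benzylic methylene of the ether A7, 2-{3,5-dimethoxy-4-[((1Z,3R)-3-{[3-methoxy-4-(triisopropylsilyloxy)phenyl]methoxy}but-1-en-1-yl)oxy]phenyl}-1,3-dioxolane, at low temperature. The carbanion would undergo a [2,3]-Wittig rearrangement through a five-membered envelope transition state, forming C7–C8 on the face from which the allylic oxygen departs and giving the homoallylic alcohol A8, whose (E)-propenyl group is a masked C9.
- In its favour: both stereocentres arise in one concerted suprafacial event from one existing stereocentre and a defined enol ether geometry. On relative control between C7 and C8 this alternative is in principle the better, since the chosen plan sets C8 in a separate protonation.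
- Against it here: the benzylic position of A7 is deactivated by the para-silyloxy and meta-methoxy donors, so deprotonation competes with ortho-lithiation and the [1,2]-shift. A7 needs an enantiopure secondary allylic ether and a geometrically pure (Z)-enol ether of the hindered phenol. A8 still requires oxidative cleavage of the propenyl group beside two electron-rich arenes and reduction, before the same acetal hydrolysis, olefination, reduction and desilylation as in the chosen plan.
- Comparison: structurally both plans make C7–C8 from a ring A one-carbon unit and a ring B aryloxy two-carbon unit and mask the ring B aldehyde as the same dioxolane; on this they are equal. Mechanistically a stoichiometric chirality transfer under strongly basic conditions stands against a catalytic enantioselective addition under mild conditions. On step economy the chosen plan is shorter by the steps needed to assemble A7 and to unmask C9.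

Key step: step 6

Assumption: the (R,SP) antipode of the ferrocenyl bisphosphine is taken to deliver boron to the C7 face that leads to 3R; if a correlation shows the opposite sense, the commercially available mirror-image ligand is used and nothing else changes.

## Route

Step 1
Reactants: 1 syringaldehyde (4-hydroxy-3,5-dimethoxybenzaldehyde); 2 ethyl bromoacetate
Product: 3 ethyl 2-(4-formyl-2,6-dimethoxyphenoxy)acetate
Conditions: K2CO3, DMF, 60 °C
Reagents that add atoms: none
Why: Williamson ether synthesis: the acidic, para-formyl-activated phenoxide of 1 displaces bromide from the unhindered primary alpha-halo ester 2; aldehyde and ester are inert to carbonate.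

Step 2
Reactants: 3 ethyl 2-(4-formyl-2,6-dimethoxyphenoxy)acetate
Product: 4 ethyl 2-[4-(1,3-dioxolan-2-yl)-2,6-dimethoxyphenoxy]acetate
Conditions: HOCH2CH2OH (1.5 equiv), pTsOH·H2O (cat.), toluene, reflux, Dean–Stark
Reagents that add atoms: ethane-1,2-diol, OCCO
Why: Acid-catalysed acetalisation with azeotropic removal of water; because the phenol is already alkylated, the dioxolane is not para to a free hydroxyl and is stable to the bases that follow, and the small excess of diol keeps transesterification of the ethyl ester low.

Step 3
Reactants: 5 vanillin (4-hydroxy-3-methoxybenzaldehyde)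
Product: 6 3-methoxy-4-(triisopropylsilyloxy)benzaldehyde
Conditions: iPr3SiCl, imidazole, DMF, rt
Reagents that add atoms: chlorotriisopropylsilane, CC(C)[Si](Cl)(C(C)C)C(C)C
Why: Silylation of a phenol with imidazole as base and nucleophilic catalyst; the bulky triisopropylsilyl ether is chosen because it must survive DBU, catalytic ethoxide, aqueous perborate and iBu2AlH and is still removed by fluoride at the end.

Step 4
Reactants: 4 ethyl 2-[4-(1,3-dioxolan-2-yl)-2,6-dimethoxyphenoxy]acetate; 6 3-methoxy-4-(triisopropylsilyloxy)benzaldehyde
Product: 8 ethyl 2-[4-(1,3-dioxolan-2-yl)-2,6-dimethoxyphenoxy]-3-hydroxy-3-[3-methoxy-4-(triisopropylsilyloxy)phenyl]propanoate (racemic, both diastereomers), via lithium ester enolate 7 (not isolated)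
Conditions: LiN(iPr)2 (commercial solution), THF, −78 °C; then 6, −78 °C; aq NH4Cl
Reagents that add atoms: none
Why: Directed aldol addition: kinetic deprotonation of the alpha-aryloxy ester at −78 °C gives the lithium enolate 7, which adds to the non-enolisable aldehyde 6 faster than it self-condenses. Both new stereocentres are uncontrolled and irrelevant, because step 5 removes them.

Step 5
Reactants: 8 ethyl 2-[4-(1,3-dioxolan-2-yl)-2,6-dimethoxyphenoxy]-3-hydroxy-3-[3-methoxy-4-(triisopropylsilyloxy)phenyl]propanoate
Product: 10 ethyl (Z)-2-[4-(1,3-dioxolan-2-yl)-2,6-dimethoxyphenoxy]-3-[3-methoxy-4-(triisopropylsilyloxy)phenyl]prop-2-enoate, via benzylic mesylate 9 (not isolated)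
Conditions: CH3SO2Cl, Et3N, CH2Cl2, 0 °C; then DBU, 0 °C to rt
Reagents that add atoms: methanesulfonyl chloride, CS(=O)(=O)Cl (its atoms are present in 9 only and leave again on elimination)
Why: Sulfonylation followed by E1cB elimination through the ester enolate; both diastereomers of 9 converge on the conjugated alkene, and the product-like transition state should favour the isomer with the ring A aryl group trans to the ester, which is the (Z)-isomer. Any minor geometric isomer is removed by chromatography or crystallisation, because the geometry fixes the facial outcome of step 6.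

Step 6
Reactants: 10 ethyl (Z)-2-[4-(1,3-dioxolan-2-yl)-2,6-dimethoxyphenoxy]-3-[3-methoxy-4-(triisopropylsilyloxy)phenyl]prop-2-enoate; 11 bis(pinacolato)diboron
Product: 12 ethyl (2S,3R)-2-[4-(1,3-dioxolan-2-yl)-2,6-dimethoxyphenoxy]-3-[3-methoxy-4-(triisopropylsilyloxy)phenyl]-3-(4,4,5,5-tetramethyl-1,3,2-dioxaborolan-2-yl)propanoate
Conditions: CuCl (5 mol%), NaOtBu (10 mol%), (R)-1-[(SP)-2-(diphenylphosphino)ferrocenyl]ethyldicyclohexylphosphine (5.5 mol%), EtOH (2 equiv), THF, 0 °C to rt; short silica plug, used at once
Reagents that add atoms: none
Why: NaOtBu turns CuCl and the bisphosphine into a monovalent copper alkoxide, which exchanges with 11 to give a chiral copper boryl complex; this adds across C7=C8 of 10 with boron on the beta carbon C7, and ethanol protonates the resulting copper enolate at C8 and regenerates the copper alkoxide. The closest known reaction type is the copper-catalysed enantioselective conjugate borylation of beta-aryl acrylates and of alpha-acylamino acrylates with B2pin2 and a chiral bisphosphine; the alpha-aryloxy group is a new substituent within that class and has not been examined. No ring is formed. C7 is controlled by the ligand: the ferrocenyl bisphosphine differentiates the two faces of the single (Z)-alkene in the borylcupration, so the geometric purity of 10 is carried over into enantiomeric purity at C7. C8 is controlled by the substrate: the enolate is expected to be protonated in the conformation that keeps C7–H in the enolate plane (least allylic 1,3-strain) and from the face opposite the electron-rich C7–B bond, which corresponds to the 2S,3R (threo-type) relationship; this is the least secure element and is verified at 13. The step needs chemoselectivity for one acceptor and tolerance of catalytic alkoxide, and the substrate provides both: the ring B aldehyde is masked as a dioxolane, the phenol is a triisopropylsilyl ether, and the proton source matches the ethyl ester so that alkoxide exchange changes nothing. Catalytic base, a temperature not above room temperature and immediate use of 12 keep the 1,2-elimination of boron and aryloxide in check.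

Step 7
Reactants: 12 ethyl (2S,3R)-2-[4-(1,3-dioxolan-2-yl)-2,6-dimethoxyphenoxy]-3-[3-methoxy-4-(triisopropylsilyloxy)phenyl]-3-(4,4,5,5-tetramethyl-1,3,2-dioxaborolan-2-yl)propanoate
Product: 13 ethyl (2S,3R)-2-[4-(1,3-dioxolan-2-yl)-2,6-dimethoxyphenoxy]-3-hydroxy-3-[3-methoxy-4-(triisopropylsilyloxy)phenyl]propanoate
Conditions: NaBO3·4H2O, THF/H2O, 0 °C to rt
Reagents that add atoms: sodium perborate tetrahydrate (NaBO3·4H2O), [Na+].[O-]OB=O.O.O.O.O
Why: Boronate oxidation: the peroxoborate anion adds to boron and the C7–B bond migrates to oxygen with retention, so 3R in 12 becomes 3R in 13; perborate is mild enough to spare ester, silyl ether and acetal. Any C8 epimer is separated here by chromatography, and the enantiomeric purity is checked at this point.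

Step 8
Reactants: 13 ethyl (2S,3R)-2-[4-(1,3-dioxolan-2-yl)-2,6-dimethoxyphenoxy]-3-hydroxy-3-[3-methoxy-4-(triisopropylsilyloxy)phenyl]propanoate
Product: 14 ethyl (2S,3R)-2-(4-formyl-2,6-dimethoxyphenoxy)-3-hydroxy-3-[3-methoxy-4-(triisopropylsilyloxy)phenyl]propanoate
Conditions: pyridinium p-toluenesulfonate (cat.), acetone/H2O, rt
Reagents that add atoms: water, O
Why: Acid-catalysed acetal hydrolysis; the electron-rich aryl dioxolane is cleaved by a weak acid, and the C7 carbinol resists ionisation because the neighbouring C8 carries an ester. The aryl silyl ether is stable to this acid.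

Step 9
Reactants: 14 ethyl (2S,3R)-2-(4-formyl-2,6-dimethoxyphenoxy)-3-hydroxy-3-[3-methoxy-4-(triisopropylsilyloxy)phenyl]propanoate; 15 ethyl 2-(triphenyl-λ5-phosphanylidene)acetate
Product: 16 ethyl (2S,3R)-2-{4-[(E)-3-ethoxy-3-oxoprop-1-en-1-yl]-2,6-dimethoxyphenoxy}-3-hydroxy-3-[3-methoxy-4-(triisopropylsilyloxy)phenyl]propanoate
Conditions: toluene, 80 °C
Reagents that add atoms: none
Why: Wittig olefination with a stabilised ylide, which gives the (E)-cinnamate and needs no added base, so the beta-hydroxy alpha-aryloxy ester is not exposed to retro-aldol or epimerising conditions.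

Step 10
Reactants: 16 ethyl (2S,3R)-2-{4-[(E)-3-ethoxy-3-oxoprop-1-en-1-yl]-2,6-dimethoxyphenoxy}-3-hydroxy-3-[3-methoxy-4-(triisopropylsilyloxy)phenyl]propanoate
Product: 17 (1R,2R)-2-{4-[(E)-3-hydroxyprop-1-en-1-yl]-2,6-dimethoxyphenoxy}-1-[3-methoxy-4-(triisopropylsilyloxy)phenyl]propane-1,3-diol
Conditions: iBu2AlH (7 equiv), CH2Cl2, −78 to 0 °C; aq potassium sodium tartrate
Reagents that add atoms: none
Why: Hydride reduction of both esters by excess iBu2AlH: the cinnamate is reduced in the 1,2-sense to the allylic alcohol and the alpha-aryloxy ester to C9–OH, while C7 is held as its aluminium alkoxide; no stereocentre is touched (the descriptor at C8 changes from S to R only because the priority of C9 falls).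

Step 11
Reactants: 17 (1R,2R)-2-{4-[(E)-3-hydroxyprop-1-en-1-yl]-2,6-dimethoxyphenoxy}-1-[3-methoxy-4-(triisopropylsilyloxy)phenyl]propane-1,3-diol
Product: 18 (1R,2R)-1-(4-hydroxy-3-methoxyphenyl)-2-{4-[(E)-3-hydroxyprop-1-en-1-yl]-2,6-dimethoxyphenoxy}propane-1,3-diol
Conditions: Bu4NF, AcOH, THF, 0 °C
Reagents that add atoms: none
Why: Fluoride-induced cleavage of the aryl O–Si bond; the acetic acid buffer keeps the liberated phenoxide protonated so that the para-hydroxybenzyl alcohol cannot eliminate to a quinone methide.

## Compound list

1 | syringaldehyde (4-hydroxy-3,5-dimethoxybenzaldehyde) | COc1cc(C=O)cc(OC)c1O | starting material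
2 | ethyl bromoacetate | CCOC(=O)CBr | starting material
3 | ethyl 2-(4-formyl-2,6-dimethoxyphenoxy)acetate | CCOC(=O)COc1c(OC)cc(C=O)cc1OC | intermediate
4 | ethyl 2-[4-(1,3-dioxolan-2-yl)-2,6-dimethoxyphenoxy]acetate | CCOC(=O)COc1c(OC)cc(C2OCCO2)cc1OC | intermediate
5 | vanillin (4-hydroxy-3-methoxybenzaldehyde) | COc1cc(C=O)ccc1O | starting material
6 | 3-methoxy-4-(triisopropylsilyloxy)benzaldehyde | COc1cc(C=O)ccc1O[Si](C(C)C)(C(C)C)C(C)C | intermediate
7 | lithium 2-[4-(1,3-dioxolan-2-yl)-2,6-dimethoxyphenoxy]-1-ethoxyethen-1-olate | [Li+].CCOC([O-])=COc1c(OC)cc(C2OCCO2)cc1OC | intermediate (not isolated)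
8 | ethyl 2-[4-(1,3-dioxolan-2-yl)-2,6-dimethoxyphenoxy]-3-hydroxy-3-[3-methoxy-4-(triisopropylsilyloxy)phenyl]propanoate (racemic, both diastereomers) | CCOC(=O)C(Oc1c(OC)cc(C2OCCO2)cc1OC)C(O)c1ccc(O[Si](C(C)C)(C(C)C)C(C)C)c(OC)c1 | intermediate
9 | ethyl 2-[4-(1,3-dioxolan-2-yl)-2,6-dimethoxyphenoxy]-3-(methanesulfonyloxy)-3-[3-methoxy-4-(triisopropylsilyloxy)phenyl]propanoate (racemic, both diastereomers) | CCOC(=O)C(Oc1c(OC)cc(C2OCCO2)cc1OC)C(OS(C)(=O)=O)c1ccc(O[Si](C(C)C)(C(C)C)C(C)C)c(OC)c1 | intermediate (not isolated)
10 | ethyl (Z)-2-[4-(1,3-dioxolan-2-yl)-2,6-dimethoxyphenoxy]-3-[3-methoxy-4-(triisopropylsilyloxy)phenyl]prop-2-enoate | CCOC(=O)/C(Oc1c(OC)cc(C2OCCO2)cc1OC)=C/c1ccc(O[Si](C(C)C)(C(C)C)C(C)C)c(OC)c1 | intermediate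
11 | bis(pinacolato)diboron | CC1(C)OB(OC1(C)C)B1OC(C)(C)C(C)(C)O1 | starting material
12 | ethyl (2S,3R)-2-[4-(1,3-dioxolan-2-yl)-2,6-dimethoxyphenoxy]-3-[3-methoxy-4-(triisopropylsilyloxy)phenyl]-3-(4,4,5,5-tetramethyl-1,3,2-dioxaborolan-2-yl)propanoate | COc1cc([C@@H](B2OC(C)(C)C(C)(C)O2)[C@@H](C(=O)OCC)Oc3c(OC)cc(C4OCCO4)cc3OC)ccc1O[Si](C(C)C)(C(C)C)C(C)C | intermediate
13 | ethyl (2S,3R)-2-[4-(1,3-dioxolan-2-yl)-2,6-dimethoxyphenoxy]-3-hydroxy-3-[3-methoxy-4-(triisopropylsilyloxy)phenyl]propanoate | COc1cc([C@@H](O)[C@@H](C(=O)OCC)Oc2c(OC)cc(C3OCCO3)cc2OC)ccc1O[Si](C(C)C)(C(C)C)C(C)C | intermediate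
14 | ethyl (2S,3R)-2-(4-formyl-2,6-dimethoxyphenoxy)-3-hydroxy-3-[3-methoxy-4-(triisopropylsilyloxy)phenyl]propanoate | COc1cc([C@@H](O)[C@@H](C(=O)OCC)Oc2c(OC)cc(C=O)cc2OC)ccc1O[Si](C(C)C)(C(C)C)C(C)C | intermediate
15 | ethyl 2-(triphenyl-λ5-phosphanylidene)acetate | CCOC(=O)C=P(c1ccccc1)(c1ccccc1)c1ccccc1 | starting material
16 | ethyl (2S,3R)-2-{4-[(E)-3-ethoxy-3-oxoprop-1-en-1-yl]-2,6-dimethoxyphenoxy}-3-hydroxy-3-[3-methoxy-4-(triisopropylsilyloxy)phenyl]propanoate | COc1cc([C@@H](O)[C@@H](C(=O)OCC)Oc2c(OC)cc(/C=C/C(=O)OCC)cc2OC)ccc1O[Si](C(C)C)(C(C)C)C(C)C | intermediate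
17 | (1R,2R)-2-{4-[(E)-3-hydroxyprop-1-en-1-yl]-2,6-dimethoxyphenoxy}-1-[3-methoxy-4-(triisopropylsilyloxy)phenyl]propane-1,3-diol | COc1cc([C@@H](O)[C@@H](CO)Oc2c(OC)cc(/C=C/CO)cc2OC)ccc1O[Si](C(C)C)(C(C)C)C(C)C | intermediate
18 | (1R,2R)-1-(4-hydroxy-3-methoxyphenyl)-2-{4-[(E)-3-hydroxyprop-1-en-1-yl]-2,6-dimethoxyphenoxy}propane-1,3-diol | COc1cc([C@@H](O)[C@@H](CO)Oc2c(OC)cc(/C=C/CO)cc2OC)ccc1O | target

## Step count and least certain steps

Total: 11 steps. Longest linear sequence: 10 steps (steps 1, 2 and 4 to 11); step 3 is a one-step branch.

**Step 6 (key step).** Three processes are most likely to fail. Borylcupration may be slow, because the alpha-aryloxy group donates into the acceptor and makes the alkene trisubstituted and hindered. Protonation at C8 may be unselective or run in the wrong sense, because that centre is under substrate control only. Boron and aryloxide may be lost by base-triggered elimination if the reaction is long. The fallback is the auxiliary-controlled aldol route; it sets out from 4 (and uses 6) and comes back at 13. Saponification of 4 (LiOH, THF/H2O, acidification to pH 4) gives 2-[4-(1,3-dioxolan-2-yl)-2,6-dimethoxyphenoxy]acetic acid F1. Acylation of (S)-4-benzyl-1,3-oxazolidin-2-one with F1 (pivaloyl chloride, Et3N, LiCl, THF) gives (4S)-4-benzyl-3-{2-[4-(1,3-dioxolan-2-yl)-2,6-dimethoxyphenoxy]acetyl}-1,3-oxazolidin-2-one F2. An Evans syn-aldol reaction of F2 with 6 (iPr2NEt added first, then Bu2BOTf, CH2Cl2, −78 to 0 °C) should give, through the chair transition state of the (Z)-boron enolate, (4S)-4-benzyl-3-{(2S,3R)-2-[4-(1,3-dioxolan-2-yl)-2,6-dimethoxyphenoxy]-3-hydroxy-3-[3-methoxy-4-(triisopropylsilyloxy)phenyl]propanoyl}-1,3-oxazolidin-2-one F3. Ethanolysis with bromomagnesium ethoxide (EtMgBr in EtOH, 0 °C) removes the auxiliary and gives 13.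

**Step 7.** The peroxoborate adduct places boron and the aryloxy group on adjacent carbons, so 1,2-elimination may compete with the 1,2-shift; the mildly alkaline medium may also cause retro-aldol cleavage or C8 epimerisation of the product. The fallback is a boron-free reduction route; it sets out from 8 and comes back at 13. Dess–Martin oxidation of 8 gives the configurationally labile beta-keto ester ethyl 2-[4-(1,3-dioxolan-2-yl)-2,6-dimethoxyphenoxy]-3-[3-methoxy-4-(triisopropylsilyloxy)phenyl]-3-oxopropanoate F4. Asymmetric transfer hydrogenation under dynamic kinetic resolution (RuCl(p-cymene)[TsDPEN], antipode chosen by correlation, HCO2H/Et3N, DMF, rt) is expected, by analogy with alpha-alkoxy beta-keto esters, to give the syn (threo-type) hydroxy ester 13.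

**Step 5.** Geometric control in the E1cB elimination may be incomplete, because the carbanion intermediate forgets the configuration of 9 and the preference rests only on product-like strain; the electron-rich benzylic mesylate may also ionise early. The fallback treats the geometry as a thermodynamic question; it sets out from 8 and comes back at 10. The crude alkene mixture, containing ethyl (E)-2-[4-(1,3-dioxolan-2-yl)-2,6-dimethoxyphenoxy]-3-[3-methoxy-4-(triisopropylsilyloxy)phenyl]prop-2-enoate F5, is equilibrated with catalytic I2 in toluene under visible light. This should move it toward 10, in which the ring A aryl group is trans to the ester; residual F5 is recycled.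

**Step 10.** Reduction of the hindered, chelated alpha-aryloxy ester may stop at the aldehyde stage, or the aluminium aldolate may fragment by retro-aldol on warming. The fallback is a stepwise reduction; it sets out from 13 and comes back at 17. LiBH4 (THF, 0 °C) reduces only the activated alpha-aryloxy ester of 13 to give (1R,2R)-2-[4-(1,3-dioxolan-2-yl)-2,6-dimethoxyphenoxy]-1-[3-methoxy-4-(triisopropylsilyloxy)phenyl]propane-1,3-diol F6. Mild hydrolysis (AcOH/THF/H2O, rt) gives 4-({(1R,2R)-1,3-dihydroxy-1-[3-methoxy-4-(triisopropylsilyloxy)phenyl]propan-2-yl}oxy)-3,5-dimethoxybenzaldehyde F7. Wittig reaction with 15 gives ethyl (E)-3-[4-({(1R,2R)-1,3-dihydroxy-1-[3-methoxy-4-(triisopropylsilyloxy)phenyl]propan-2-yl}oxy)-3,5-dimethoxyphenyl]prop-2-enoate F8. iBu2AlH then has only one unhindered cinnamate ester to reduce and gives 17.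

## Further compounds

F1 | step 6 | 2-[4-(1,3-dioxolan-2-yl)-2,6-dimethoxyphenoxy]acetic acid | OC(=O)COc1c(OC)cc(C2OCCO2)cc1OC
F2 | step 6 | (4S)-4-benzyl-3-{2-[4-(1,3-dioxolan-2-yl)-2,6-dimethoxyphenoxy]acetyl}-1,3-oxazolidin-2-one | O=C(COc1c(OC)cc(C2OCCO2)cc1OC)N3[C@@H](Cc4ccccc4)COC3=O
F3 | step 6 | (4S)-4-benzyl-3-{(2S,3R)-2-[4-(1,3-dioxolan-2-yl)-2,6-dimethoxyphenoxy]-3-hydroxy-3-[3-methoxy-4-(triisopropylsilyloxy)phenyl]propanoyl}-1,3-oxazolidin-2-one | COc1cc([C@@H](O)[C@@H](C(=O)N2[C@@H](Cc3ccccc3)COC2=O)Oc4c(OC)cc(C5OCCO5)cc4OC)ccc1O[Si](C(C)C)(C(C)C)C(C)C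
F4 | step 7 | ethyl 2-[4-(1,3-dioxolan-2-yl)-2,6-dimethoxyphenoxy]-3-[3-methoxy-4-(triisopropylsilyloxy)phenyl]-3-oxopropanoate (racemic) | CCOC(=O)C(Oc1c(OC)cc(C2OCCO2)cc1OC)C(=O)c1ccc(O[Si](C(C)C)(C(C)C)C(C)C)c(OC)c1
F5 | step 5 | ethyl (E)-2-[4-(1,3-dioxolan-2-yl)-2,6-dimethoxyphenoxy]-3-[3-methoxy-4-(triisopropylsilyloxy)phenyl]prop-2-enoate | CCOC(=O)/C(Oc1c(OC)cc(C2OCCO2)cc1OC)=C\c1ccc(O[Si](C(C)C)(C(C)C)C(C)C)c(OC)c1
F6 | step 10 | (1R,2R)-2-[4-(1,3-dioxolan-2-yl)-2,6-dimethoxyphenoxy]-1-[3-methoxy-4-(triisopropylsilyloxy)phenyl]propane-1,3-diol | COc1cc([C@@H](O)[C@@H](CO)Oc2c(OC)cc(C3OCCO3)cc2OC)ccc1O[Si](C(C)C)(C(C)C)C(C)C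
F7 | step 10 | 4-({(1R,2R)-1,3-dihydroxy-1-[3-methoxy-4-(triisopropylsilyloxy)phenyl]propan-2-yl}oxy)-3,5-dimethoxybenzaldehyde | COc1cc([C@@H](O)[C@@H](CO)Oc2c(OC)cc(C=O)cc2OC)ccc1O[Si](C(C)C)(C(C)C)C(C)C
F8 | step 10 | ethyl (E)-3-[4-({(1R,2R)-1,3-dihydroxy-1-[3-methoxy-4-(triisopropylsilyloxy)phenyl]propan-2-yl}oxy)-3,5-dimethoxyphenyl]prop-2-enoate | COc1cc([C@@H](O)[C@@H](CO)Oc2c(OC)cc(/C=C/C(=O)OCC)cc2OC)ccc1O[Si](C(C)C)(C(C)C)C(C)C
A1 | alternative 1 | methyl (2E,4S)-4-(tert-butyldimethylsilyloxy)-4-[3-methoxy-4-(triisopropylsilyloxy)phenyl]but-2-en-1-yl carbonate | COc1cc([C@@H](O[Si](C)(C)C(C)(C)C)/C=C/COC(=O)OC)ccc1O[Si](C(C)C)(C(C)C)C(C)C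
A2 | alternative 1 | 4-bromo-2,6-dimethoxyphenol | COc1cc(Br)cc(OC)c1O
A3 | alternative 1 | 5-bromo-2-({(1R,2R)-1-(tert-butyldimethylsilyloxy)-1-[3-methoxy-4-(triisopropylsilyloxy)phenyl]but-3-en-2-yl}oxy)-1,3-dimethoxybenzene | COc1cc([C@@H](O[Si](C)(C)C(C)(C)C)[C@@H](C=C)Oc2c(OC)cc(Br)cc2OC)ccc1O[Si](C(C)C)(C(C)C)C(C)C
A4 | alternative 2 | (2R)-3-(tert-butyldimethylsilyloxy)-2-{4-[(E)-3-(tert-butyldimethylsilyloxy)prop-1-en-1-yl]-2,6-dimethoxyphenoxy}propanal | O=C[C@@H](CO[Si](C)(C)C(C)(C)C)Oc1c(OC)cc(/C=C/CO[Si](C)(C)C(C)(C)C)cc1OC
A5 | alternative 2 | [4-(tert-butyldimethylsilyloxy)-3-methoxyphenyl]magnesium bromide | COc1cc([Mg]Br)ccc1O[Si](C)(C)C(C)(C)C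
A6 | alternative 2 | (1R,2R)-3-(tert-butyldimethylsilyloxy)-1-[4-(tert-butyldimethylsilyloxy)-3-methoxyphenyl]-2-{4-[(E)-3-(tert-butyldimethylsilyloxy)prop-1-en-1-yl]-2,6-dimethoxyphenoxy}propan-1-ol | COc1cc([C@@H](O)[C@@H](CO[Si](C)(C)C(C)(C)C)Oc2c(OC)cc(/C=C/CO[Si](C)(C)C(C)(C)C)cc2OC)ccc1O[Si](C)(C)C(C)(C)C
A7 | alternative 3 | 2-{3,5-dimethoxy-4-[((1Z,3R)-3-{[3-methoxy-4-(triisopropylsilyloxy)phenyl]methoxy}but-1-en-1-yl)oxy]phenyl}-1,3-dioxolane | C[C@@H](OCc1ccc(O[Si](C(C)C)(C(C)C)C(C)C)c(OC)c1)/C=C\Oc1c(OC)cc(C2OCCO2)cc1OC
A8 | alternative 3 | (1R,2R,3E)-2-[4-(1,3-dioxolan-2-yl)-2,6-dimethoxyphenoxy]-1-[3-methoxy-4-(triisopropylsilyloxy)phenyl]pent-3-en-1-ol | COc1cc([C@@H](O)[C@@H](/C=C/C)Oc2c(OC)cc(C3OCCO3)cc2OC)ccc1O[Si](C(C)C)(C(C)C)C(C)C
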